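The G left over at the last reading is what my colleague and I disputed over these flasks.

| setting | amber | grey | teal | green | Monday's | Wednesday's |
|---|---|---|---|---|---|---|
| G | 0.10 M | 0.10 M | 0.10 M | 0.13 M | 0.15 M | 0.10 M |
| E | 0.014 M | 0.027 M | 0.040 M | 0.050 M | 0.0120 M | 0.0500 M |
| temperature | 55 °C | 66 °C | 55 °C | 66 °C | 60 °C | 60 °C |
| remark | run made earlier | run made earlier | run made earlier | run made earlier |  |  |
| time |  |  |  |  | 8.0 h | 8.0 h |

| run | time / h | J / % | X / % | G / % |
|---|---|---|---|---|
| amber | 1.50 | 8.9 | 2.9 | 73.5 |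
| amber | 3.00 | 10.5 | 8.7 | 63.2 |
| amber | 5.00 | 11.0 | 17.6 | 52.7 |
| amber | 6.00 | 11.4 | 21.8 | 46.9 |
| amber | 8.00 | 11.2 | 29.0 | 37.0 |
| grey | 0.667 | 5.2 | 2.7 | 79.5 |
| grey | 2.00 | 6.6 | 13.2 | 61.8 |
| grey | 4.00 | 7.5 | 25.9 | 41.0 |
| grey | 6.00 | 8.9 | 38.0 | 23.7 |
| grey | 8.00 | 8.4 | 47.5 | 9.9 |
| teal | 0.667 | 5.3 | 0.8 | 81.4 |
| teal | 1.33 | 8.6 | 2.9 | 73.6 |
| teal | 2.50 | 10.2 | 7.3 | 63.2 |
| teal | 4.00 | 10.0 | 13.2 | 51.9 |
| teal | 8.00 | 11.3 | 28.0 | 26.0 |
| green | 1.50 | 4.3 | 7.2 | 73.6 |
| green | 3.00 | 5.7 | 14.1 | 57.4 |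
| green | 5.00 | 6.3 | 24.5 | 40.7 |
| green | 6.00 | 6.6 | 28.6 | 32.6 |
| green | 8.00 | 6.6 | 34.9 | 19.7 |

(scatter of a reading: 0.5 percentage points)

- the flask that ends with the higher share of J in all that became J or X, or "neither" when 2 percentage points or less lies between them (Monday's / Wednesday's / neither)
- share of J in all that became J or X, Monday's
- share of J in all that became J or X, Wednesday's

- at the start none of G is in solution
- what has only dissolved of G counts as not reacted
- a reading or a percentage of J counts all its forms, free or not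

My colleague reads the G column. Teal kept 26.0% of its G at 55 °C, and grey kept 9.9% at 66 °C with less E. Wednesday's, with more E than Monday's and a smaller charge of G, should therefore come near the end of its G by 8.0 h. On this view J then stops being fed and sinks while X goes on, so Monday's ends ahead.

I read the ratio of two peaks. In amber, from 3.00 h to the last reading, J moves from 10.5% to 11.2% while X climbs from 8.7% to 29.0%, so I divide cJ by the mean rate of X, which is cX/t. That gives a time, t·cJ/cX, which reads 3.12 h at 5.00 h in amber and 1.29 h at 5.00 h in green. At the last readings it is 3.09 h for amber and 3.23 h for teal, then 1.41 h for grey and 1.51 h for green. Each pair shares a temperature but differs in E, green also in G, and the pairs lie well apart. So I take the geometric mean of each pair and interpolate its logarithm in temperature, which gives 2.23 h at 60 °C. This is the lead time τ, the hours of X-making that equal the J standing in the flask. The selectivity for J is then τ/(τ+t), which is 21.8% for both flasks, so I say neither.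

The forecast takes my side by its own road: neither, with 20.8% (18.5% to 23.5%) for Monday's and 22.2% (19.5% to 25.5%) for Wednesday's. Its ground is that “This cap is independent of E and of G charged”. Where I have one figure, it has two, 1.4 percentage points apart.

The simulation gives 19.8% for Monday's and 20.0% for Wednesday's: neither.

    Z ⇌ J (K = 0.810, k = 5.90 × 10⁻⁴ /s, Ea = 89.0 kJ/mol, ΔH = −31.0 kJ/mol)
    J ⇌ X (K = 12.0, k = 2.00 × 10⁻⁴ /s, Ea = 97.0 kJ/mol, ΔH = −50.0 kJ/mol)
    D ⇌ J, rate k3*(cs3 - [J]) while solid is left; crystals form when [J] > cs3 (solubility = 0.0750 M, k = 0.00400 /s)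
    G ⇌ Z, rate k4*(cs4 - [Z]) while solid is left; crystals form when [Z] > cs4 (solubility = 16.0 mM, k = 9.80 × 10⁻⁴ /s)
    Z + E → Q (k = 0.00250 /M/s, Ea = 56.0 kJ/mol)
    (constants at 60 °C)

Wednesday's lead time comes back as 2.00 h, with J at 9.47% and solid G at 8.71% at 8.00 h. The end of the G that my colleague expected appears in a neighbour, Wednesday's with 0.20 M of E, which is 2.00 equiv to G. There τ promises 21.8%, but at 8.0 h that flask holds J at 1.04% and X at 20.0%. This is a lead time of 0.416 h and a share of 4.91%. G is the charge that runs out first there, with 0.94% left, solid or dissolved.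

(The data are simulated with made-up constants; scatter was added.)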